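Its constants were chosen freely; the flask was simulated.

**Acid ratio.** Substrate leaves this flask by two paths, and at the charge they stand in the ratio 2.61. This acid ratio is the rate constant of the acid-catalysed step times [acid], over twice the self-condensation constant times [substrate]. With [acid] steady, it grows as [substrate] falls.

substrate 0.050 M; acid 5.00 mM; scavenger 0.0500 M; time 25 h

    weak acid + scavenger → scavenged by-product (k1 = 0.032 M⁻¹ s⁻¹)
    2 substrate → self-condensation product (k2 = 6.7 × 10⁻⁵ M⁻¹ s⁻¹)
    substrate + weak acid ⇌ idle adduct, settled at all times (K3 = 15 M⁻¹)
    substrate + acid → weak acid + acid + target (k4 = 0.0035 M⁻¹ s⁻¹)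
    substrate → weak acid + target (k5 = 1.1 × 10⁻⁷ s⁻¹)
    weak acid ⇌ conjugate base + acid, settled at all times (K6 = 5.0 × 10⁻⁹ M)

- part of the substrate that has reacted at 25 h
- pH of the solution at 25 h

- acid is the free proton; pH is minus the decimal logarithm of its molar concentration
- percentages count the substrate that a species holds: one self-condensation product counts as two
- weak acid is meant together with its idle adduct
- a doubled species enters its step squared and goes two at a time
- run time (flask): 25 h

**Frozen acid.** A hand reckoning freezes [acid]. The catalysed step returns its acid, and the weak acid's constant 5.0 × 10⁻⁹ M lies far below 5.00 mM. Substrate then runs on a pseudo-first-order clock with half-life 11 h. The uncatalysed step, with half-life 73 d, is much slower than the run and is dropped.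

**Time.** Over 25 h the clock by itself leaves the fraction 0.207. Integrating with self-condensation gives f/(1+(1−f)/ratio), or 15.9 % left. The hand answer is 84.1 % reacted.

**Acid charge.** More acid shortens the clock, and that pushes conversion up. It also raises the ratio, which by hand turns more of the substrate used towards target.

**Substrate charge.** The clock ignores this charge. More substrate lowers the ratio and favours self-condensation.

**Scavenger charge.** Integrating the ratio gives a target share of 69.3 %. That makes 0.0346 M of weak acid, less than the 0.0500 M of scavenger. Free weak acid has a half-life of 0.12 h and should start near 5.47 × 10⁻⁴ M, which ties up 0.820 % of the substrate as idle adduct. More scavenger should change conversion little.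

**The forecast.** It gives 84.1 % reacted and pH 2.3, holding that “Free acid stays at 5.00 mM”. It keeps the uncatalysed step, which the hand reckoning dropped, and the two conversions coincide.

**The result.** The simulation gives 84.1 % and pH 2.30, as forecast. Moved by a factor of 1.3, the settings rank: time (7.6 points), then acid (6.1 points), then substrate (1 points), then scavenger (under 0.05 points). Conversion shifts 5 points at 4.03 mM or 6.32 mM of acid. At 25.0 h this flask's ratio reads 16, which is the charge value over the 16 % of substrate left, 16.3, and target stands at 69.4 % against 14.7 % of self-condensation product. The neighbour charged with 0.0013 M of acid starts at a ratio of 0.679, and its target, 27.8 %, stands level with its self-condensation product, 28.0 %.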